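**Plan**

- Retrosynthesis: the two ring B phenols are masked as TIPS ethers; ring C is then cut at C4–C4a and at O1–C2 in one operation. This gives ring A phenol 6 and 2-arylacrolein 12, which carries C2, C3, C4 and ring B.
- Enabling feature: ring C (O1, C2, C3, C4, C4a, C8a) is a 2H-pyran fused to ring A. It is the closed valence tautomer of the vinyl ortho-quinone methide O1=C8a–C4a=C4–C3=C2. C2 is a CH2 group, and the two ortho carbons of phenol 6 are equivalent by symmetry.
- Forward, ring A fragment: directed metalation and prenylation of the TIPS ether of 3,5-dimethoxyphenol, then desilylation. Ring B fragment: borylation and Suzuki–Miyaura coupling of bis-TIPS 4-bromoresorcinol with 2-bromoallyl alcohol, then MnO2 oxidation.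
- Ring C arises in step 7 by boron-templated ortho-hydroxyalkylation, ortho-quinone methide formation and oxa-6π electrocyclisation; buffered fluoride then frees the two phenols.
- Stereochemistry: the target has no stereocentre and no stereogenic double bond. The only transient stereocentre (C4 of dioxaborin 13) is erased within step 7.

Key step: step 7

Remark: 3,5-dimethoxyphenol, prenyl bromide, 4-bromoresorcinol and 2-bromoprop-2-en-1-ol are taken as commercial; enal 12 is assumed to dimerise on storage, as 2-arylacroleins do, and is carried into step 7 at once.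

**Route**

Step 1
Reactants: 1 3,5-dimethoxyphenol
Product: 2 (3,5-dimethoxyphenoxy)triisopropylsilane
Conditions: TIPSCl (1.2 equiv), imidazole (2.5 equiv), DMF, rt
Reagents that add atoms: chlorotriisopropylsilane (TIPSCl), CC(C)[Si](Cl)(C(C)C)C(C)C
Why: Imidazole-promoted silylation of a phenol (silyl ether formation); the bulky, poorly coordinating OTIPS group should later shield its two neighbouring ring carbons from metalation.

Step 2
Reactants: 2 (3,5-dimethoxyphenoxy)triisopropylsilane; 3 prenyl bromide (1-bromo-3-methylbut-2-ene)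
Product: 5 [3,5-dimethoxy-4-(3-methylbut-2-enyl)phenoxy]triisopropylsilane, via aryllithium 4 (not isolated)
Conditions: n-BuLi (1.15 equiv), THF, 0 °C to rt; then 3, −78 °C to rt
Reagents that add atoms: none
Why: Directed ortho-metalation, in which the two methoxy groups together guide n-BuLi to the carbon between them, followed by SN2 alkylation of the 2,6-dimethoxyaryllithium at the primary allylic bromide.

Step 3
Reactants: 5 [3,5-dimethoxy-4-(3-methylbut-2-enyl)phenoxy]triisopropylsilane
Product: 6 3,5-dimethoxy-4-(3-methylbut-2-enyl)phenol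
Conditions: TBAF (1.1 equiv), AcOH (1.1 equiv), THF, 0 °C
Reagents that add atoms: none
Why: Fluoride-induced desilylation of an aryl silyl ether, driven by the Si–F bond, with acetic acid protonating the phenoxide so that the electron-rich phenol is not exposed to base.

Step 4
Reactants: 7 4-bromoresorcinol (4-bromobenzene-1,3-diol)
Product: 8 1-bromo-2,4-bis(triisopropylsilyloxy)benzene
Conditions: TIPSCl (2.5 equiv), imidazole (5 equiv), DMF, rt to 40 °C
Reagents that add atoms: chlorotriisopropylsilane (TIPSCl), CC(C)[Si](Cl)(C(C)C)C(C)C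
Why: Double silylation of the two phenols (silyl ether formation); TIPS is chosen because it should survive aqueous base, hot acetic acid and MnO2 and still leave with fluoride at the end.

Step 5
Reactants: 8 1-bromo-2,4-bis(triisopropylsilyloxy)benzene; 9 2-bromoprop-2-en-1-ol
Product: 11 2-[2,4-bis(triisopropylsilyloxy)phenyl]prop-2-en-1-ol, via aryl pinacol boronate 10 (not isolated)
Conditions: B2pin2 (1.1 equiv), PdCl2(dppf) (5 mol %), KOAc (3 equiv), 1,4-dioxane, 90 °C; then 9 (1.3 equiv), aq. K3PO4, 80 °C
Reagents that add atoms: none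
Why: Miyaura borylation of the aryl bromide followed in the same flask by Suzuki–Miyaura coupling with the vinyl bromide, which tolerates the free allylic hydroxyl and avoids an ortho-silyloxy aryllithium that could suffer oxygen-to-carbon silyl migration.

Step 6
Reactants: 11 2-[2,4-bis(triisopropylsilyloxy)phenyl]prop-2-en-1-ol
Product: 12 2-[2,4-bis(triisopropylsilyloxy)phenyl]prop-2-enal
Conditions: activated MnO2 (excess), CH2Cl2, rt; filtered and used at once
Reagents that add atoms: none
Why: Heterogeneous MnO2 oxidation of an allylic alcohol should stop at the enal under neutral conditions that leave the aryl silyl ethers untouched.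

Step 7
Reactants: 6 3,5-dimethoxy-4-(3-methylbut-2-enyl)phenol; 12 2-[2,4-bis(triisopropylsilyloxy)phenyl]prop-2-enal
Product: 15 3-[2,4-bis(triisopropylsilyloxy)phenyl]-5,7-dimethoxy-6-(3-methylbut-2-enyl)-2H-chromene, via benzodioxaborin 13 (not isolated), via vinyl ortho-quinone methide 14 (not isolated)
Conditions: PhB(OH)2 (1.0 equiv), AcOH, toluene, reflux with Dean–Stark trap, 12 added slowly
Reagents that add atoms: none
Why: PhB(OH)2 esterifies phenol 6 and binds aldehyde 12, so that one ortho carbon of ring A attacks the aldehyde carbon through a six-membered boron-bridged transition state (bond C4–C4a) and the resulting ortho-hydroxybenzyl alcohol closes the temporary 1,3,2-dioxaborin ring of 13 by boronate ester condensation with loss of water. Hot acetic acid then opens 13 by heterolysis of the benzylic and allylic C4–O bond, which the 5- and 7-methoxy groups assist, and loss of the PhB(O) unit leaves vinyl ortho-quinone methide 14, whose 1-oxatriene O1=C8a–C4a=C4–C3=C2 closes ring C by a thermal disrotatory oxa-6π electrocyclisation (bond O1–C2) that restores the aromaticity of ring A. The closest known reaction type is the arylboronic acid-mediated condensation of phenols with α,β-unsaturated aldehydes to 2H-chromenes. No stereocentre has to be controlled, since C4 of 13 forms as a racemate and becomes trigonal in 14, and C2 is a CH2 group, so the closure of ring C creates none. The step needs attack at the carbonyl carbon of 12 and not at its unsubstituted alkene terminus, which the boron tether secures by holding the carbonyl carbon at the ortho carbon; it needs no site selection on ring A, because the two ortho carbons of 6 are equivalent by symmetry, the para carbon carries the prenyl group, and product 15 has no free phenol left for a second annulation.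

Step 8
Reactants: 15 3-[2,4-bis(triisopropylsilyloxy)phenyl]-5,7-dimethoxy-6-(3-methylbut-2-enyl)-2H-chromene
Product: 16 dehydroglyasperin D
Conditions: TBAF (2.4 equiv), AcOH (2.4 equiv), degassed THF, 0 °C, argon
Reagents that add atoms: none
Why: Fluoride-induced cleavage of both aryl silyl ethers under buffered, oxygen-free conditions, which should spare the acid-sensitive 2′-hydroxyisoflav-3-ene and the prenyl group.

**Compound list**

1 | 3,5-dimethoxyphenol | COc1cc(O)cc(OC)c1 | starting material
2 | (3,5-dimethoxyphenoxy)triisopropylsilane | COc1cc(OC)cc(O[Si](C(C)C)(C(C)C)C(C)C)c1 | intermediate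
3 | prenyl bromide (1-bromo-3-methylbut-2-ene) | CC(C)=CCBr | starting material
4 | [2,6-dimethoxy-4-(triisopropylsilyloxy)phenyl]lithium (not isolated) | COc1cc(O[Si](C(C)C)(C(C)C)C(C)C)cc(OC)c1[Li] | intermediate
5 | [3,5-dimethoxy-4-(3-methylbut-2-enyl)phenoxy]triisopropylsilane | COc1cc(O[Si](C(C)C)(C(C)C)C(C)C)cc(OC)c1CC=C(C)C | intermediate
6 | 3,5-dimethoxy-4-(3-methylbut-2-enyl)phenol | COc1cc(O)cc(OC)c1CC=C(C)C | intermediate
7 | 4-bromoresorcinol (4-bromobenzene-1,3-diol) | Oc1ccc(Br)c(O)c1 | starting material
8 | 1-bromo-2,4-bis(triisopropylsilyloxy)benzene | Brc1ccc(O[Si](C(C)C)(C(C)C)C(C)C)cc1O[Si](C(C)C)(C(C)C)C(C)C | intermediate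
9 | 2-bromoprop-2-en-1-ol | OCC(Br)=C | starting material
10 | 2-[2,4-bis(triisopropylsilyloxy)phenyl]-4,4,5,5-tetramethyl-1,3,2-dioxaborolane (not isolated) | CC1(C)OB(OC1(C)C)c1ccc(O[Si](C(C)C)(C(C)C)C(C)C)cc1O[Si](C(C)C)(C(C)C)C(C)C | intermediate
11 | 2-[2,4-bis(triisopropylsilyloxy)phenyl]prop-2-en-1-ol | C=C(CO)c1ccc(O[Si](C(C)C)(C(C)C)C(C)C)cc1O[Si](C(C)C)(C(C)C)C(C)C | intermediate
12 | 2-[2,4-bis(triisopropylsilyloxy)phenyl]prop-2-enal | C=C(C=O)c1ccc(O[Si](C(C)C)(C(C)C)C(C)C)cc1O[Si](C(C)C)(C(C)C)C(C)C | intermediate
13 | 4-{1-[2,4-bis(triisopropylsilyloxy)phenyl]ethenyl}-5,7-dimethoxy-6-(3-methylbut-2-enyl)-2-phenyl-4H-1,3,2-benzodioxaborinine (racemic at C4, not isolated) | COc1cc2OB(c3ccccc3)OC(C(=C)c3ccc(O[Si](C(C)C)(C(C)C)C(C)C)cc3O[Si](C(C)C)(C(C)C)C(C)C)c2c(OC)c1CC=C(C)C | intermediate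
14 | (Z)-6-{2-[2,4-bis(triisopropylsilyloxy)phenyl]prop-2-enylidene}-3,5-dimethoxy-4-(3-methylbut-2-enyl)cyclohexa-2,4-dien-1-one (vinyl group on the side of the ring carbonyl, the geometry that cyclises; not isolated) | O=C1C=C(OC)C(CC=C(C)C)=C(OC)/C1=C/C(=C)c2ccc(O[Si](C(C)C)(C(C)C)C(C)C)cc2O[Si](C(C)C)(C(C)C)C(C)C | intermediate
15 | 3-[2,4-bis(triisopropylsilyloxy)phenyl]-5,7-dimethoxy-6-(3-methylbut-2-enyl)-2H-chromene | COc1cc2c(c(OC)c1CC=C(C)C)C=C(c1ccc(O[Si](C(C)C)(C(C)C)C(C)C)cc1O[Si](C(C)C)(C(C)C)C(C)C)CO2 | intermediate
16 | dehydroglyasperin D, 4-[5,7-dimethoxy-6-(3-methylbut-2-enyl)-2H-chromen-3-yl]benzene-1,3-diol (achiral) | COc1cc2c(c(OC)c1CC=C(C)C)C=C(c1ccc(O)cc1O)CO2 | target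

**Count**

Total steps: 8. Longest linear sequence: 5 steps (steps 1, 2, 3, 7, 8, or equally steps 4, 5, 6, 7, 8).

**Steps most likely to fail**

Step 7. The ring A carbon may add to the unsubstituted alkene terminus of the enal (conjugate attack, which would give the 4H-chromene connectivity), and the 2-arylacrolein may dimerise or polymerise at reflux before it is consumed. The fallback sets out from 6 and 12 and comes back at 15. It makes the two bonds one after the other by ionic steps. Base-catalysed oxa-Michael addition of phenol 6 to enal 12 (DBU cat., MeCN, 0 °C to rt) should form the O1–C2 bond and give 3-[3,5-dimethoxy-4-(3-methylbut-2-enyl)phenoxy]-2-[2,4-bis(triisopropylsilyloxy)phenyl]propanal F1 as a racemate. Mild acid (PPTS, toluene, 60 °C, molecular sieves) should then close the C4–C4a bond by intramolecular Friedel–Crafts hydroxyalkylation at the activated ortho carbon and dehydrate the benzylic alcohol to 15.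

Step 5. The electron-rich, ortho-oxygenated aryl boronate may lose boron by protodeboronation, transmetalation next to the OTIPS group may be slow, and the ortho silyl ether may be partly lost in hot aqueous base. The fallback sets out from 8 and comes back at 11. It uses the arene as the electrophile under neutral conditions and brings in the oxygen by C–H oxidation. Stille coupling of 8 with tributyl(isopropenyl)stannane (Pd(PPh3)4, toluene, 100 °C) should give 1-(prop-1-en-2-yl)-2,4-bis(triisopropylsilyloxy)benzene F2. Allylic oxidation of its only allylic C–H position (SeO2 cat., t-BuOOH, CH2Cl2, rt; ene reaction then 2,3-sigmatropic shift) should give alcohol 11; any enal formed by over-oxidation is 12 itself.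

Step 2. Metalation may occur next to the silyloxy group, followed by oxygen-to-carbon silyl migration, so that regiocontrol is lost. The fallback sets out from 3 and comes back at 6, with the regiochemistry fixed by a symmetric arene. Commercial 1,3-dimethoxybenzene is lithiated between its methoxy groups (n-BuLi, THF, 0 °C to rt) to (2,6-dimethoxyphenyl)lithium F3, which is alkylated with 3 to 1,3-dimethoxy-2-(3-methylbut-2-enyl)benzene F4. Sterically controlled iridium-catalysed C–H borylation ([Ir(cod)OMe]2, 4,4′-di-tert-butyl-2,2′-bipyridine, B2pin2, THF, 60 °C) should take place at the only ring C–H without an ortho neighbour and give 2-[3,5-dimethoxy-4-(3-methylbut-2-enyl)phenyl]-4,4,5,5-tetramethyl-1,3,2-dioxaborolane F5. Oxidation of the C–B bond (NaBO3·4H2O, THF/H2O, rt) should give phenol 6.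

**Further compounds**

F1 | step 7 | 3-[3,5-dimethoxy-4-(3-methylbut-2-enyl)phenoxy]-2-[2,4-bis(triisopropylsilyloxy)phenyl]propanal (racemic) | O=CC(COc1cc(OC)c(CC=C(C)C)c(OC)c1)c1ccc(O[Si](C(C)C)(C(C)C)C(C)C)cc1O[Si](C(C)C)(C(C)C)C(C)C
F2 | step 5 | 1-(prop-1-en-2-yl)-2,4-bis(triisopropylsilyloxy)benzene | C=C(C)c1ccc(O[Si](C(C)C)(C(C)C)C(C)C)cc1O[Si](C(C)C)(C(C)C)C(C)C
F3 | step 2 | (2,6-dimethoxyphenyl)lithium | [Li]c1c(OC)cccc1OC
F4 | step 2 | 1,3-dimethoxy-2-(3-methylbut-2-enyl)benzene | COc1cccc(OC)c1CC=C(C)C
F5 | step 2 | 2-[3,5-dimethoxy-4-(3-methylbut-2-enyl)phenyl]-4,4,5,5-tetramethyl-1,3,2-dioxaborolane | COc1cc(B2OC(C)(C)C(C)(C)O2)cc(OC)c1CC=C(C)C
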